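Assumption: plakortolide numbering is used (C1 lactone C=O, C2 CH2, C3 CH–OO, C4 C(Me)–O(lactone), C5 CH2, C6 C(Me)–OO, C7–C15 chain); the target is (3S,4S,6R), with the C9-aryl chain cis to the lactone ring and the two methyls cis to each other.

**Retrosynthetic overview**
1. Target ⇐ phenol desilylation and diimide saturation of a C7≡C8 alkyne.
2. Key C6–C7 disconnection: Cu(I)-catalysed alkynylation of the C6 peroxycarbenium ion of a bicyclic methoxy peroxyketal with a 9-aryl-non-1-yne (fragment union, sets C6).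
3. Peroxyketal ⇐ γ-methallyl butenolide by ozonolysis in MeOH and intramolecular peroxy-Michael addition (sets C3). Ring order: lactone first, 1,2-dioxane second.
4. Butenolide ⇐ (R)-2-methylglycidol (source of C4) + isopropenyl Grignard (Cu-catalysed), oxidation, ketenylidene-phosphorane annulation.
5. Arylalkyne ⇐ B-alkyl Suzuki coupling of 4-iodophenol TIPS ether with the 9-BBN adduct of TMS-non-8-en-1-yne (7-bromoheptene + TMS-acetylene).

**Route**

Step 1
Reactants: 1 (R)-2-methylglycidol; 2 isopropenylmagnesium bromide (3 equiv)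
Product: 3 (S)-2,4-dimethylpent-4-ene-1,2-diol
Conditions: CuI (10 mol%), THF, −30 → 0 °C; aq NH4Cl
Reagents that add atoms: none
Why: Cu-catalysed Grignard opening of the epoxide (SN2 at the unhindered CH2 terminus) forms C5–C6 and leaves the chiral-pool quaternary carbinol (future C4) untouched.

Step 2
Reactants: 3 (S)-2,4-dimethylpent-4-ene-1,2-diol
Product: 4 (S)-2-hydroxy-2,4-dimethylpent-4-enal
Conditions: SO3·pyridine, DMSO, i-Pr2NEt, CH2Cl2, 0 °C; used crude
Reagents that add atoms: none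
Why: Parikh–Doering oxidation takes only the primary alcohol, without glycol cleavage, and the α-carbon is quaternary so it cannot epimerise.

Step 3
Reactants: 4 (S)-2-hydroxy-2,4-dimethylpent-4-enal
Product: 6 (S)-5-methyl-5-(2-methylallyl)furan-2(5H)-one, via acyl ylide 5 (not isolated)
Conditions: Ph3P=C=C=O (1.2 equiv), toluene, 90 °C
Reagents that add atoms: (triphenylphosphoranylidene)ketene (Bestmann ylide), O=C=C=P(c1ccccc1)(c1ccccc1)c1ccccc1
Why: The tertiary OH adds to the cumulated ylide to give an ester-stabilised ylide that closes on the aldehyde by intramolecular Wittig olefination, giving the butenolide (C1, C2) with ring-enforced Z geometry.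

Step 4
Reactants: 6 (S)-5-methyl-5-(2-methylallyl)furan-2(5H)-one
Product: 8 (4aS,7aS)-3-methoxy-3,4a-dimethyltetrahydrofuro[3,2-c][1,2]dioxin-6(3H)-one (C6 ketal epimers), via hydroperoxy ketal 7 (not isolated)
Conditions: O3, CH2Cl2/MeOH 4:1, −78 °C (Sudan III end point); N2 purge, concentrate; Et2NH (0.5 equiv), CF3CH2OH, rt
Reagents that add atoms: ozone, [O-][O+]=O; methanol, CO
Why: Ozone cleaves only the electron-rich 1,1-disubstituted alkene and MeOH traps the ketone oxide as the hydroperoxy ketal (Criegee ozonolysis in a participating solvent), whose OOH then adds to the butenolide (base-mediated 6-exo peroxy-Michael) from the face of the C5 tether, forcing the cis ring fusion (3S from 4S); the C6 ketal epimers converge later.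

Step 5
Reactants: 9 4-iodophenol
Product: 10 (4-iodophenoxy)triisopropylsilane
Conditions: TIPSCl, imidazole, DMF, rt
Reagents that add atoms: chlorotriisopropylsilane, CC(C)[Si](Cl)(C(C)C)C(C)C
Why: Standard phenol silylation; the TIPS ether survives the aqueous base, K2CO3/MeOH, TMSOTf and diimide steps and comes off with fluoride without harming the O–O bond.

Step 6
Reactants: 11 7-bromohept-1-ene; 12 ethynyltrimethylsilane
Product: 14 trimethyl(non-8-en-1-yn-1-yl)silane, via lithium acetylide 13 (not isolated)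
Conditions: n-BuLi, THF, −78 °C; then 11, DMPU, −78 °C → rt
Reagents that add atoms: none
Why: SN2 alkylation of the lithium acetylide with a primary bromide in a dipolar cosolvent.

Step 7
Reactants: 14 trimethyl(non-8-en-1-yn-1-yl)silane; 10 (4-iodophenoxy)triisopropylsilane
Product: 16 trimethyl{9-[4-(triisopropylsilyloxy)phenyl]non-1-yn-1-yl}silane, via alkylborane 15 (not isolated)
Conditions: 9-BBN, THF, 0 °C → rt; then 10, PdCl2(dppf) (5 mol%), 3 M aq K3PO4, THF/DMF, 50 °C
Reagents that add atoms: none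
Why: 9-BBN hydroborates the terminal alkene anti-Markovnikov in preference to the silyl alkyne, and the B-alkyl Suzuki–Miyaura coupling with the aryl iodide forms the aryl–C15 bond.

Step 8
Reactants: 16 trimethyl{9-[4-(triisopropylsilyloxy)phenyl]non-1-yn-1-yl}silane
Product: 17 triisopropyl[4-(non-8-yn-1-yl)phenoxy]silane
Conditions: K2CO3 (cat.), MeOH/THF, rt, short reaction time
Reagents that add atoms: none
Why: Methanolysis of the alkynyl C–Si bond is much faster than cleavage of the hindered aryl TIPS ether.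

Step 9
Reactants: 8 (4aS,7aS)-3-methoxy-3,4a-dimethyltetrahydrofuro[3,2-c][1,2]dioxin-6(3H)-one; 17 triisopropyl[4-(non-8-yn-1-yl)phenoxy]silane (1.5 equiv)
Product: 19 (3S,4aS,7aS)-3,4a-dimethyl-3-{9-[4-(triisopropylsilyloxy)phenyl]non-1-yn-1-yl}tetrahydrofuro[3,2-c][1,2]dioxin-6(3H)-one, via peroxycarbenium triflate 18 (not isolated)
Conditions: Cu(MeCN)4PF6 (10 mol%), 2,6-lutidine (1.5 equiv), TMSOTf (1.3 equiv), 4 Å MS, CH2Cl2/Et2O, −40 → −20 °C
Reagents that add atoms: none
Why: Proposed new method: Cu(I)-catalysed alkynylation of a cyclic peroxyketal, in which TMSOTf ionises the C6–OMe bond to the six-membered peroxycarbenium ion 18 and a Cu(I) acetylide formed from 17 with lutidine (alkyne C–H functionalisation) attacks C6 axially on the half-chair that keeps C4-Me pseudo-equatorial and the C4–O(lactone) bond pseudo-axial, so the alkynyl group enters cis to the lactone oxygen and C6-Me ends cis to C4-Me (6S here, 6R after saturation); the weak pyridine base keeps α-deprotonation of 18 slow and reversible, and MeCN-ligated Cu(I) at low temperature should spare the O–O bond; the closest known reaction types are Cu(I)-catalysed alkynylation of oxocarbenium ions generated from ketals with TMSOTf, and Lewis-acid substitution of peroxyketals by allylsilanes via peroxycarbenium ions.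

Step 10
Reactants: 19 (3S,4aS,7aS)-3,4a-dimethyl-3-{9-[4-(triisopropylsilyloxy)phenyl]non-1-yn-1-yl}tetrahydrofuro[3,2-c][1,2]dioxin-6(3H)-one
Product: 21 (3R,4aS,7aS)-3,4a-dimethyl-3-{9-[4-(triisopropylsilyloxy)phenyl]nonyl}tetrahydrofuro[3,2-c][1,2]dioxin-6(3H)-one, via Z-alkene 20 (not isolated)
Conditions: KO2CN=NCO2K (20 equiv), AcOH (slow addition), CH2Cl2/MeOH, 0 °C → rt, recharged until complete
Reagents that add atoms: none
Why: Diimide reduction transfers H2 concertedly to C≡C and then C=C while leaving the O–O bond, lactone and aryl silyl ether intact; C6 is quaternary and keeps its configuration (the descriptor changes only through CIP priorities).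

Step 11
Reactants: 21 (3R,4aS,7aS)-3,4a-dimethyl-3-{9-[4-(triisopropylsilyloxy)phenyl]nonyl}tetrahydrofuro[3,2-c][1,2]dioxin-6(3H)-one
Product: 22 plakortolide F, (3R,4aS,7aS)-3-[9-(4-hydroxyphenyl)nonyl]-3,4a-dimethyltetrahydrofuro[3,2-c][1,2]dioxin-6(3H)-one
Conditions: TBAF/AcOH (1:1), THF, 0 °C
Reagents that add atoms: none
Why: Buffered fluoride cleaves the aryl silyl ether (phenoxide leaving group) without base-induced retro-Michael opening of the peroxylactone.

**Compound list**
1 | (R)-2-methylglycidol, [(2R)-2-methyloxiran-2-yl]methanol | OC[C@]1(C)CO1 | starting material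
2 | isopropenylmagnesium bromide | C=C(C)[Mg]Br | starting material
3 | (S)-2,4-dimethylpent-4-ene-1,2-diol | C=C(C)C[C@](C)(O)CO | intermediate
4 | (S)-2-hydroxy-2,4-dimethylpent-4-enal | C=C(C)C[C@](C)(O)C=O | intermediate
5 | (S)-2,4-dimethyl-1-oxopent-4-en-2-yl (triphenylphosphoranylidene)acetate (acyl ylide, not isolated) | C=C(C)C[C@@](C)(C=O)OC(=O)C=P(c1ccccc1)(c1ccccc1)c1ccccc1 | intermediate
6 | (S)-5-methyl-5-(2-methylallyl)furan-2(5H)-one | C=C(C)C[C@]1(C)OC(=O)C=C1 | intermediate
7 | (5S)-5-(2-hydroperoxy-2-methoxypropyl)-5-methylfuran-2(5H)-one (ketal epimers, not isolated) | COC(C)(OO)C[C@]1(C)OC(=O)C=C1 | intermediate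
8 | (4aS,7aS)-3-methoxy-3,4a-dimethyltetrahydrofuro[3,2-c][1,2]dioxin-6(3H)-one (cis-fused; epimers at the ketal carbon C6) | COC1(C)C[C@]2(C)OC(=O)C[C@@H]2OO1 | intermediate
9 | 4-iodophenol | Oc1ccc(I)cc1 | starting material
10 | (4-iodophenoxy)triisopropylsilane | CC(C)[Si](Oc1ccc(I)cc1)(C(C)C)C(C)C | intermediate
11 | 7-bromohept-1-ene | C=CCCCCCBr | starting material
12 | ethynyltrimethylsilane | C#C[Si](C)(C)C | starting material
13 | lithium (trimethylsilyl)acetylide (not isolated) | [Li]C#C[Si](C)(C)C | intermediate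
14 | trimethyl(non-8-en-1-yn-1-yl)silane | C=CCCCCCC#C[Si](C)(C)C | intermediate
15 | 9-[9-(trimethylsilyl)non-8-yn-1-yl]-9-borabicyclo[3.3.1]nonane (not isolated) | C[Si](C)(C)C#CCCCCCCCB1C2CCCC1CCC2 | intermediate
16 | trimethyl{9-[4-(triisopropylsilyloxy)phenyl]non-1-yn-1-yl}silane | C[Si](C)(C)C#CCCCCCCCc1ccc(O[Si](C(C)C)(C(C)C)C(C)C)cc1 | intermediate
17 | triisopropyl[4-(non-8-yn-1-yl)phenoxy]silane | C#CCCCCCCCc1ccc(O[Si](C(C)C)(C(C)C)C(C)C)cc1 | intermediate
18 | (4aS,7aS)-3,4a-dimethyl-6-oxo-4,4a,7,7a-tetrahydro-6H-furo[3,2-c][1,2]dioxin-2-ium triflate (C6 peroxycarbenium ion, not isolated) | CC1=[O+]O[C@H]2CC(=O)O[C@@]2(C)C1.[O-]S(=O)(=O)C(F)(F)F | intermediate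
19 | (3S,4aS,7aS)-3,4a-dimethyl-3-{9-[4-(triisopropylsilyloxy)phenyl]non-1-yn-1-yl}tetrahydrofuro[3,2-c][1,2]dioxin-6(3H)-one (alkynyl cis to lactone O) | C[C@@]1(C#CCCCCCCCc2ccc(O[Si](C(C)C)(C(C)C)C(C)C)cc2)C[C@]2(C)OC(=O)C[C@@H]2OO1 | intermediate
20 | (3S,4aS,7aS)-3,4a-dimethyl-3-{(Z)-9-[4-(triisopropylsilyloxy)phenyl]non-1-en-1-yl}tetrahydrofuro[3,2-c][1,2]dioxin-6(3H)-one (not isolated) | C[C@@]1(/C=C\CCCCCCCc2ccc(O[Si](C(C)C)(C(C)C)C(C)C)cc2)C[C@]2(C)OC(=O)C[C@@H]2OO1 | intermediate
21 | (3R,4aS,7aS)-3,4a-dimethyl-3-{9-[4-(triisopropylsilyloxy)phenyl]nonyl}tetrahydrofuro[3,2-c][1,2]dioxin-6(3H)-one | C[C@@]1(CCCCCCCCCc2ccc(O[Si](C(C)C)(C(C)C)C(C)C)cc2)C[C@]2(C)OC(=O)C[C@@H]2OO1 | intermediate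
22 | plakortolide F, (3R,4aS,7aS)-3-[9-(4-hydroxyphenyl)nonyl]-3,4a-dimethyltetrahydrofuro[3,2-c][1,2]dioxin-6(3H)-one | C[C@@]1(CCCCCCCCCc2ccc(O)cc2)C[C@]2(C)OC(=O)C[C@@H]2OO1 | target

**Totals**
Total step count: 11. Longest linear sequence: 7 (steps 1, 2, 3, 4, 9, 10, 11). The arylalkyne branch (steps 5–8) adds 4 steps in parallel.

**Three steps most likely to fail, with fallbacks**

Step 9 (the new Cu-catalysed alkynylation; the risks are α-deprotonation of the peroxycarbenium ion, Cu(I)/O–O redox and facial selectivity). The fallback uses known chemistry, sets out from 8 and comes back to the route at 21. Lewis-acid allylation of the peroxyketal (allyltrimethylsilane, SnCl4, CH2Cl2, −78 °C; Hosomi–Sakurai-type capture of the same peroxycarbenium ion, same facial bias) gives (3R,4aS,7aS)-3-allyl-3,4a-dimethyltetrahydrofuro[3,2-c][1,2]dioxin-6(3H)-one F1. In parallel, excess octa-1,7-diene is mono-hydroborated with 9-BBN to 9-(oct-7-en-1-yl)-9-borabicyclo[3.3.1]nonane F2, which is coupled with 10 under the step 7 conditions to give triisopropyl[4-(oct-7-en-1-yl)phenoxy]silane F3. Ru-catalysed cross-metathesis of F1 with F3 (Grubbs II, CH2Cl2, 40 °C) gives (3R,4aS,7aS)-3,4a-dimethyl-3-{(E)-9-[4-(triisopropylsilyloxy)phenyl]non-2-en-1-yl}tetrahydrofuro[3,2-c][1,2]dioxin-6(3H)-one F4, and the diimide protocol of step 10 reduces this unhindered alkene to 21.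

Step 4 (ozonolysis/peroxy-Michael cascade; the risks are over-ozonolysis of the butenolide, the direction of ozonide cleavage and handling of the hydroperoxy ketal). The fallback sets out from 6 and comes back at 7. Ozonolysis in CH2Cl2 at −78 °C with Me2S work-up gives the isolable ketone (S)-5-methyl-5-(2-oxopropyl)furan-2(5H)-one F5. Perhydrolysis–ketalisation of the ketone (urea·H2O2, Sc(OTf)3 cat., MeOH, rt) then gives hydroperoxy ketal 7, which is cyclised with Et2NH/CF3CH2OH to 8 as in step 4.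

Step 3 (Bestmann annulation on a hindered, sensitive tertiary α-hydroxy aldehyde; the risks are slow O–H addition and aldehyde oligomerisation). The fallback sets out from 4 and comes back at 5. Acylation with bromoacetyl bromide (pyridine, CH2Cl2, 0 °C) gives (S)-2,4-dimethyl-1-oxopent-4-en-2-yl bromoacetate F6. PPh3 in MeCN converts it to {2-[(S)-2,4-dimethyl-1-oxopent-4-en-2-yl]oxy-2-oxoethyl}triphenylphosphonium bromide F7, and Et3N at rt generates ylide 5, which closes to 6 by the same intramolecular Wittig reaction.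

**Further compounds**
F1 | step 9 | (3R,4aS,7aS)-3-allyl-3,4a-dimethyltetrahydrofuro[3,2-c][1,2]dioxin-6(3H)-one | C[C@@]1(CC=C)C[C@]2(C)OC(=O)C[C@@H]2OO1
F2 | step 9 | 9-(oct-7-en-1-yl)-9-borabicyclo[3.3.1]nonane | C=CCCCCCCB1C2CCCC1CCC2
F3 | step 9 | triisopropyl[4-(oct-7-en-1-yl)phenoxy]silane | C=CCCCCCCc1ccc(O[Si](C(C)C)(C(C)C)C(C)C)cc1
F4 | step 9 | (3R,4aS,7aS)-3,4a-dimethyl-3-{(E)-9-[4-(triisopropylsilyloxy)phenyl]non-2-en-1-yl}tetrahydrofuro[3,2-c][1,2]dioxin-6(3H)-one | C[C@@]1(C/C=C/CCCCCCc2ccc(O[Si](C(C)C)(C(C)C)C(C)C)cc2)C[C@]2(C)OC(=O)C[C@@H]2OO1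
F5 | step 4 | (S)-5-methyl-5-(2-oxopropyl)furan-2(5H)-one | CC(=O)C[C@]1(C)OC(=O)C=C1
F6 | step 3 | (S)-2,4-dimethyl-1-oxopent-4-en-2-yl bromoacetate | C=C(C)C[C@@](C)(C=O)OC(=O)CBr
F7 | step 3 | {2-[(S)-2,4-dimethyl-1-oxopent-4-en-2-yl]oxy-2-oxoethyl}triphenylphosphonium bromide | C=C(C)C[C@@](C)(C=O)OC(=O)C[P+](c1ccccc1)(c1ccccc1)c1ccccc1.[Br-]
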